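**Retrosynthetic overview**

1. The target is traced back, by buffered global desilylation and oxidation of the side-chain carbinol, to a fully silylated 2,3,6,7-tetrahydrobenzofuran.
2. Key disconnection (benzofuran numbering; the side-chain carbonyl carbon is called C8): the C3a–C4 bond of the carbocycle together with O1–C7a of the dihydrofuran. Both rings open to an acyclic 1,5-diyne with one free secondary hydroxyl. Forward, the dihydrofuran closes first and its enol ether then closes the carbocycle in the same gold-catalysed operation.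
3. Enabling feature: the diene C7a=C3a–C4(OMe)=C5. C3a is the nucleophilic β-carbon of the ring enol ether O1–C7a=C3a, and C4(OMe)=C5–H is the hydro-functionalised form of a methyl ynol ether MeO–C4≡C5, whose O-bearing carbon is electrophilic under π-acid activation.
4. The diyne comes from a trans-aryl epoxide and an alkynylalane (C3–C3a bond, inversion at C3, which becomes the cis-2,3 relationship on ring closure).
5. The epoxide comes from methyl 4-hydroxy-3-iodobenzoate by Heck reaction and Shi epoxidation. The alkyne part comes from an Evans crotonate syn-aldol with 3-phenylpropanal, dibromo-olefination, ozonolysis and Felkin–Anh addition of lithium methoxyacetylide.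

Key step: step 15

Remark on the chemistry: the L-fructose-derived Shi ketone is assumed to show the mirror-image face selectivity of the usual D-fructose-derived ketone on trans-β-alkylstyrenes; the configuration at C8 is free (it becomes the ketone) and is chosen so that it reinforces Felkin–Anh control in step 12.

**Route**

Step 1
Reactants: 1 methyl 4-hydroxy-3-iodobenzoate
Product: 2 methyl 3-iodo-4-(triisopropylsilyloxy)benzoate
Conditions: TIPSCl, imidazole, DMF, 23 °C
Reagents that add atoms: chlorotriisopropylsilane, CC(C)[Si](Cl)(C(C)C)C(C)C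
Why: Silyl ether formation on a phenol; the bulky triisopropylsilyl group should survive the aqueous base of step 4 and keep the phenol oxygen from adding to the alkyne in step 15.

Step 2
Reactants: 2 methyl 3-iodo-4-(triisopropylsilyloxy)benzoate; 3 2-methylbut-3-en-2-ol
Product: 4 methyl 3-[(E)-3-hydroxy-3-methylbut-1-enyl]-4-(triisopropylsilyloxy)benzoate
Conditions: Pd(OAc)2 (5 mol%), P(o-tol)3, Et3N, MeCN, 80 °C
Reagents that add atoms: none
Why: Heck reaction of an aryl iodide with a monosubstituted alkene whose carbinol carbon has no hydrogen, so that syn-insertion and syn-β-hydride elimination should give only the (E)-styrene.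

Step 3
Reactants: 4 methyl 3-[(E)-3-hydroxy-3-methylbut-1-enyl]-4-(triisopropylsilyloxy)benzoate
Product: 5 methyl 3-[(E)-3-methyl-3-(triethylsilyloxy)but-1-enyl]-4-(triisopropylsilyloxy)benzoate
Conditions: TESOTf, 2,6-lutidine, CH2Cl2, −78 → 0 °C
Reagents that add atoms: triethylsilyl trifluoromethanesulfonate, CC[Si](CC)(CC)OS(=O)(=O)C(F)(F)F
Why: Silylation of a hindered tertiary alcohol with a silyl triflate under lutidine buffering; this oxygen must be masked because it would otherwise add 5-exo to the alkyne in step 15.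

Step 4
Reactants: 5 methyl 3-[(E)-3-methyl-3-(triethylsilyloxy)but-1-enyl]-4-(triisopropylsilyloxy)benzoate
Product: 6 methyl 3-{(2S,3R)-3-[2-(triethylsilyloxy)propan-2-yl]oxiran-2-yl}-4-(triisopropylsilyloxy)benzoate
Conditions: L-fructose-derived Shi ketone (1,2:4,5-di-O-isopropylidene-β-L-erythro-2,3-hexodiulo-2,6-pyranose, 30 mol%), 2KHSO5·KHSO4·K2SO4, K2CO3, Bu4NHSO4, MeCN/CH2(OMe)2/aq. buffer pH 10.5, 0 °C
Reagents that add atoms: potassium peroxymonosulfate (active salt of Oxone), [K+].[O-]S(=O)(=O)OO
Why: Shi epoxidation of a trans-disubstituted styrene through the spiro dioxirane transition state; the chiral ketone should set both epoxide carbons (the later C3 and C2) and the (E)-alkene fixes the trans relationship.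

Step 5
Reactants: 7 (R)-4-benzyloxazolidin-2-one; 8 (E,E)-crotonic anhydride
Product: 9 (R)-4-benzyl-3-[(E)-but-2-enoyl]oxazolidin-2-one
Conditions: Et3N, LiCl, THF, −20 → 23 °C
Reagents that add atoms: none
Why: N-acylation of the oxazolidinone by the anhydride under LiCl/Et3N activation, a standard way to make Evans imides without strong base.

Step 6
Reactants: 9 (R)-4-benzyl-3-[(E)-but-2-enoyl]oxazolidin-2-one; 10 3-phenylpropanal
Product: 12 (R)-4-benzyl-3-[(2R,3S)-2-ethenyl-3-hydroxy-5-phenylpentanoyl]oxazolidin-2-one, via boron dienolate 11 (not isolated)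
Conditions: Bu2BOTf, Et3N, CH2Cl2, −78 → 0 °C; then 10, −78 → 0 °C; pH 7 buffer, MeOH, H2O2
Reagents that add atoms: none
Why: Evans syn-aldol of the Z-boron dienolate, which should react at its α-carbon through a Zimmerman–Traxler transition state; the (R)-auxiliary sets C7 and C8 as (2R,3S) with the vinyl group as a latent C6 aldehyde.

Step 7
Reactants: 12 (R)-4-benzyl-3-[(2R,3S)-2-ethenyl-3-hydroxy-5-phenylpentanoyl]oxazolidin-2-one
Product: 13 (R)-4-benzyl-3-[(2R,3S)-2-ethenyl-5-phenyl-3-(triethylsilyloxy)pentanoyl]oxazolidin-2-one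
Conditions: TESOTf, 2,6-lutidine, CH2Cl2, −78 °C
Reagents that add atoms: triethylsilyl trifluoromethanesulfonate, CC[Si](CC)(CC)OS(=O)(=O)C(F)(F)F
Why: Silyl ether formation; a non-chelating triethylsilyl group is chosen for C8–O because it must later be removed in the presence of a tert-butyldimethylsilyl ether and must not chelate in step 12.

Step 8
Reactants: 13 (R)-4-benzyl-3-[(2R,3S)-2-ethenyl-5-phenyl-3-(triethylsilyloxy)pentanoyl]oxazolidin-2-one
Product: 14 (2S,3S)-2-ethenyl-5-phenyl-3-(triethylsilyloxy)pentan-1-ol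
Conditions: LiBH4, MeOH (1 equiv), Et2O, 0 °C
Reagents that add atoms: none
Why: Reductive cleavage of the imide by LiBH4 should give the primary alcohol (the later C7a) without touching the α-stereocentre.

Step 9
Reactants: 14 (2S,3S)-2-ethenyl-5-phenyl-3-(triethylsilyloxy)pentan-1-ol
Product: 15 (2R,3S)-2-ethenyl-5-phenyl-3-(triethylsilyloxy)pentanal
Conditions: Dess–Martin periodinane, pyridine, CH2Cl2, 0 °C; used crude
Reagents that add atoms: none
Why: Dess–Martin oxidation is non-basic enough that the α-vinyl aldehyde should neither epimerise nor move its double bond into conjugation.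

Step 10
Reactants: 15 (2R,3S)-2-ethenyl-5-phenyl-3-(triethylsilyloxy)pentanal
Product: 16 [(3S,4S)-6,6-dibromo-4-ethenyl-1-phenylhex-5-en-3-yl]oxy(triethyl)silane
Conditions: CBr4, PPh3, Zn, CH2Cl2, 23 °C (ylide formation); then 15, 0 → 23 °C
Reagents that add atoms: carbon tetrabromide, BrC(Br)(Br)Br
Why: Ramirez dibromo-olefination (first half of the Corey–Fuchs reaction); the 1,1-dibromoalkene is a masked alkyne that is inert to ozone and does not make the neighbouring C–H as acidic as an alkyne would.

Step 11
Reactants: 16 [(3S,4S)-6,6-dibromo-4-ethenyl-1-phenylhex-5-en-3-yl]oxy(triethyl)silane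
Product: 18 (2S,3S)-2-(2,2-dibromoethenyl)-5-phenyl-3-(triethylsilyloxy)pentanal, via secondary ozonide 17 (not isolated)
Conditions: O3, CH2Cl2, −78 °C, stopped at first excess; then PPh3, −78 → 23 °C; used crude
Reagents that add atoms: ozone, [O-][O+]=O
Why: Ozonolysis should be chemoselective for the electron-rich monosubstituted alkene over the electron-poor dibromoalkene, and reductive work-up gives the C6 aldehyde.

Step 12
Reactants: 18 (2S,3S)-2-(2,2-dibromoethenyl)-5-phenyl-3-(triethylsilyloxy)pentanal; 19 2-chloro-1,1-dimethoxyethane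
Product: 21 (3R,4R)-6,6-dibromo-1-methoxy-4-[(1S)-3-phenyl-1-(triethylsilyloxy)propyl]hex-5-en-1-yn-3-ol, via lithium methoxyacetylide 20 (not isolated)
Conditions: 19, LiNEt2 (3.0 equiv), THF, 0 °C; then 18, −78 °C; aq. NH4Cl
Reagents that add atoms: none
Why: 1,2-Addition of an alkoxyacetylide to an α-branched aldehyde under Felkin–Anh control, with the silyloxyalkyl branch anti to the nucleophile and 1,3-anti induction from the β-silyloxy group acting in the same direction, should set the C6 carbinol as (3R) and install the methyl ynol ether in one step.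

Step 13
Reactants: 21 (3R,4R)-6,6-dibromo-1-methoxy-4-[(1S)-3-phenyl-1-(triethylsilyloxy)propyl]hex-5-en-1-yn-3-ol
Product: 22 (3S,4R)-1,1-dibromo-4-(tert-butyldimethylsilyloxy)-6-methoxy-3-[(1S)-3-phenyl-1-(triethylsilyloxy)propyl]hex-1-en-5-yne
Conditions: TBSCl, imidazole, DMAP (cat.), DMF, 23 °C
Reagents that add atoms: tert-butylchlorodimethylsilane, CC(C)(C)[Si](C)(C)Cl
Why: Silyl ether formation under non-acidic conditions that the ynol ether tolerates; a silyloxy group at C6 is a poor leaving group, which protects against ionisation next to the ynol ether.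

Step 14
Reactants: 22 (3S,4R)-1,1-dibromo-4-(tert-butyldimethylsilyloxy)-6-methoxy-3-[(1S)-3-phenyl-1-(triethylsilyloxy)propyl]hex-1-en-5-yne; 6 methyl 3-{(2S,3R)-3-[2-(triethylsilyloxy)propan-2-yl]oxiran-2-yl}-4-(triisopropylsilyloxy)benzoate
Product: 25 methyl 3-[(1R,2R)-1-{(3S,4R)-4-(tert-butyldimethylsilyloxy)-6-methoxy-3-[(1S)-3-phenyl-1-(triethylsilyloxy)propyl]hexa-1,5-diyn-1-yl}-2-hydroxy-3-methyl-3-(triethylsilyloxy)butyl]-4-(triisopropylsilyloxy)benzoate, via lithium acetylide 23 (not isolated), via diethylalkynylalane 24 (not isolated)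
Conditions: 22, n-BuLi (2 equiv), THF/PhMe, −78 → 0 °C; Et2AlCl, 0 °C; then 6, PhMe, 0 → 23 °C; aq. KNaC4H4O6
Reagents that add atoms: none
Why: The second half of the Corey–Fuchs reaction (Fritsch–Buttenberg–Wiechell rearrangement) gives the acetylide, whose alane should open the trans-epoxide by SN2 attack at the benzylic carbon (the other carbon is neopentyl-like) with inversion, so that C3 is set anti to C2–O and the later ring closure gives the cis-2,3-disubstituted dihydrofuran, while the alane leaves the methyl ester alone.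

Step 15
Reactants: 25 methyl 3-[(1R,2R)-1-{(3S,4R)-4-(tert-butyldimethylsilyloxy)-6-methoxy-3-[(1S)-3-phenyl-1-(triethylsilyloxy)propyl]hexa-1,5-diyn-1-yl}-2-hydroxy-3-methyl-3-(triethylsilyloxy)butyl]-4-(triisopropylsilyloxy)benzoate
Product: 27 methyl 3-[(2R,3S,6S,7S)-6-(tert-butyldimethylsilyloxy)-4-methoxy-7-[(1S)-3-phenyl-1-(triethylsilyloxy)propyl]-2-[2-(triethylsilyloxy)propan-2-yl]-2,3,6,7-tetrahydro-1-benzofuran-3-yl]-4-(triisopropylsilyloxy)benzoate, via dihydrofuran enol ether 26 (not isolated)
Conditions: [(t-Bu)2(2-biphenylyl)PAu(NCMe)]SbF6 (5 mol%), 2,6-di-tert-butylpyridine (10 mol%), 4 Å MS, CH2Cl2, −20 → 23 °C; Et3N quench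
Reagents that add atoms: none
Why: Proposed new method: the cationic monovalent gold centre should first activate the internal alkyne for anti attack of the only free hydroxyl (C2–OH) on C7a, a 5-endo-dig oxa-cyclisation that closes the dihydrofuran ring and gives enol ether 26 after protodeauration; the catalyst should then turn the ynol ether into a gold-bound ketenium ion whose O-bearing carbon C4 is attacked by the enol ether β-carbon C3a in a 6-endo-dig carbocyclisation that closes the six-membered carbocycle, after which loss of the C3a proton and protodeauration at C5 release the diene. The closest known reaction types are the gold-catalysed 5-endo-dig cycloisomerisation of homopropargylic alcohols to 2,3-dihydrofurans and the π-acid- or proton-triggered 6-endo cyclisation of oxygen-substituted 1,5-enynes to oxygenated cyclohexadienes; running both in one cascade on a 1,5-diyne with an alkyl ynol ether is new. No stereocentre is formed: C2, C3, C6 and C7 are carried in from 25, and none is acidified because C8 is still a silyl ether and not a ketone. The step needs chemoselectivity among five oxygen functions, secured by leaving only the C2 hydroxyl free and by the bulky aryl silyl ether; regioselectivity of C–C bond formation, secured by the methoxy group, which makes only C4 electrophilic (6-endo over 5-exo); and the right position of the ring enol ether, secured because deprotonation at C3a and not at C7 gives the conjugated bis(enol ether) diene. The geometry is matched, since O1 and C4 must end up anti across the former C3a≡C7a triple bond, which is what the two fused rings require. Molecular sieves and the hindered pyridine should keep water and free acid away, so that hydration of the ynol ether and acid-promoted loss of the C6 silyloxy group with aromatisation are suppressed.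

Step 16
Reactants: 27 methyl 3-[(2R,3S,6S,7S)-6-(tert-butyldimethylsilyloxy)-4-methoxy-7-[(1S)-3-phenyl-1-(triethylsilyloxy)propyl]-2-[2-(triethylsilyloxy)propan-2-yl]-2,3,6,7-tetrahydro-1-benzofuran-3-yl]-4-(triisopropylsilyloxy)benzoate
Product: 28 methyl 3-[(2R,3S,6S,7S)-6-(tert-butyldimethylsilyloxy)-7-[(1S)-1-hydroxy-3-phenylpropyl]-4-methoxy-2-[2-(triethylsilyloxy)propan-2-yl]-2,3,6,7-tetrahydro-1-benzofuran-3-yl]-4-(triisopropylsilyloxy)benzoate
Conditions: HF·pyridine, excess pyridine, THF, 0 °C
Reagents that add atoms: none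
Why: Selective desilylation: with pyridine-buffered HF a secondary triethylsilyl ether should cleave well before the secondary tert-butyldimethylsilyl, the hindered tertiary triethylsilyl and the aryl triisopropylsilyl ethers, and any loss of the tertiary group would converge again in step 18.

Step 17
Reactants: 28 methyl 3-[(2R,3S,6S,7S)-6-(tert-butyldimethylsilyloxy)-7-[(1S)-1-hydroxy-3-phenylpropyl]-4-methoxy-2-[2-(triethylsilyloxy)propan-2-yl]-2,3,6,7-tetrahydro-1-benzofuran-3-yl]-4-(triisopropylsilyloxy)benzoate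
Product: 29 methyl 3-[(2R,3S,6S,7S)-6-(tert-butyldimethylsilyloxy)-4-methoxy-7-(3-phenylpropanoyl)-2-[2-(triethylsilyloxy)propan-2-yl]-2,3,6,7-tetrahydro-1-benzofuran-3-yl]-4-(triisopropylsilyloxy)benzoate
Conditions: Dess–Martin periodinane, pyridine, CH2Cl2, 0 °C
Reagents that add atoms: none
Why: Dess–Martin oxidation of the only free secondary alcohol under pyridine buffering should give the C8 ketone without acid (enol ethers) or strong base (the now acidic C7–H and the β-silyloxy group).

Step 18
Reactants: 29 methyl 3-[(2R,3S,6S,7S)-6-(tert-butyldimethylsilyloxy)-4-methoxy-7-(3-phenylpropanoyl)-2-[2-(triethylsilyloxy)propan-2-yl]-2,3,6,7-tetrahydro-1-benzofuran-3-yl]-4-(triisopropylsilyloxy)benzoate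
Product: 30 methyl 4-hydroxy-3-[(2R,3S,6S,7S)-6-hydroxy-2-(2-hydroxypropan-2-yl)-4-methoxy-7-(3-phenylpropanoyl)-2,3,6,7-tetrahydro-1-benzofuran-3-yl]benzoate
Conditions: Bu4NF, AcOH (1:1), THF, 0 → 23 °C; pH 7 work-up
Reagents that add atoms: none
Why: Global fluoride desilylation buffered with acetic acid should free the C6 hydroxyl, the tertiary alcohol and the phenol while avoiding the base-induced β-elimination and aromatisation or C7 epimerisation to which the β-hydroxy ketone is prone.

**Compound list**

1 | methyl 4-hydroxy-3-iodobenzoate | COC(=O)c1ccc(O)c(I)c1 | starting material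
2 | methyl 3-iodo-4-(triisopropylsilyloxy)benzoate | COC(=O)c1ccc(O[Si](C(C)C)(C(C)C)C(C)C)c(I)c1 | intermediate
3 | 2-methylbut-3-en-2-ol | C=CC(C)(C)O | starting material
4 | methyl 3-[(E)-3-hydroxy-3-methylbut-1-enyl]-4-(triisopropylsilyloxy)benzoate | COC(=O)c1ccc(O[Si](C(C)C)(C(C)C)C(C)C)c(/C=C/C(C)(C)O)c1 | intermediate
5 | methyl 3-[(E)-3-methyl-3-(triethylsilyloxy)but-1-enyl]-4-(triisopropylsilyloxy)benzoate | COC(=O)c1ccc(O[Si](C(C)C)(C(C)C)C(C)C)c(/C=C/C(C)(C)O[Si](CC)(CC)CC)c1 | intermediate
6 | methyl 3-{(2S,3R)-3-[2-(triethylsilyloxy)propan-2-yl]oxiran-2-yl}-4-(triisopropylsilyloxy)benzoate (trans-epoxide) | COC(=O)c1ccc(O[Si](C(C)C)(C(C)C)C(C)C)c([C@@H]2O[C@H]2C(C)(C)O[Si](CC)(CC)CC)c1 | intermediate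
7 | (R)-4-benzyloxazolidin-2-one | O=C1N[C@H](Cc2ccccc2)CO1 | starting material
8 | (E,E)-crotonic anhydride | C/C=C/C(=O)OC(=O)/C=C/C | starting material
9 | (R)-4-benzyl-3-[(E)-but-2-enoyl]oxazolidin-2-one | C/C=C/C(=O)N1[C@H](Cc2ccccc2)COC1=O | intermediate
10 | 3-phenylpropanal | O=CCCc1ccccc1 | starting material
11 | Z(O)-dibutylboron dienolate of 9 | C=C/C=C(\OB(CCCC)CCCC)N1[C@H](Cc2ccccc2)COC1=O | intermediate
12 | (R)-4-benzyl-3-[(2R,3S)-2-ethenyl-3-hydroxy-5-phenylpentanoyl]oxazolidin-2-one | O=C(N1[C@H](Cc2ccccc2)COC1=O)[C@H](C=C)[C@@H](O)CCc1ccccc1 | intermediate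
13 | (R)-4-benzyl-3-[(2R,3S)-2-ethenyl-5-phenyl-3-(triethylsilyloxy)pentanoyl]oxazolidin-2-one | O=C(N1[C@H](Cc2ccccc2)COC1=O)[C@H](C=C)[C@@H](O[Si](CC)(CC)CC)CCc1ccccc1 | intermediate
14 | (2S,3S)-2-ethenyl-5-phenyl-3-(triethylsilyloxy)pentan-1-ol | OC[C@H](C=C)[C@@H](O[Si](CC)(CC)CC)CCc1ccccc1 | intermediate
15 | (2R,3S)-2-ethenyl-5-phenyl-3-(triethylsilyloxy)pentanal | O=C[C@H](C=C)[C@@H](O[Si](CC)(CC)CC)CCc1ccccc1 | intermediate
16 | [(3S,4S)-6,6-dibromo-4-ethenyl-1-phenylhex-5-en-3-yl]oxy(triethyl)silane | BrC(Br)=C[C@H](C=C)[C@@H](O[Si](CC)(CC)CC)CCc1ccccc1 | intermediate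
17 | secondary ozonide (1,2,4-trioxolane) at the vinyl group of 16, mixture of epimers at the trioxolane carbon | BrC(Br)=C[C@H](C2OOCO2)[C@@H](O[Si](CC)(CC)CC)CCc1ccccc1 | intermediate
18 | (2S,3S)-2-(2,2-dibromoethenyl)-5-phenyl-3-(triethylsilyloxy)pentanal | BrC(Br)=C[C@H](C=O)[C@@H](O[Si](CC)(CC)CC)CCc1ccccc1 | intermediate
19 | 2-chloro-1,1-dimethoxyethane (chloroacetaldehyde dimethyl acetal) | COC(CCl)OC | starting material
20 | lithium methoxyacetylide | [Li]C#COC | intermediate
21 | (3R,4R)-6,6-dibromo-1-methoxy-4-[(1S)-3-phenyl-1-(triethylsilyloxy)propyl]hex-5-en-1-yn-3-ol | BrC(Br)=C[C@@H]([C@@H](O[Si](CC)(CC)CC)CCc1ccccc1)[C@@H](O)C#COC | intermediate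
22 | (3S,4R)-1,1-dibromo-4-(tert-butyldimethylsilyloxy)-6-methoxy-3-[(1S)-3-phenyl-1-(triethylsilyloxy)propyl]hex-1-en-5-yne | BrC(Br)=C[C@@H]([C@@H](O[Si](CC)(CC)CC)CCc1ccccc1)[C@@H](O[Si](C)(C)C(C)(C)C)C#COC | intermediate
23 | lithium acetylide derived from 22 | [Li]C#C[C@@H]([C@@H](O[Si](CC)(CC)CC)CCc1ccccc1)[C@@H](O[Si](C)(C)C(C)(C)C)C#COC | intermediate
24 | diethyl(alkynyl)alane derived from 23 | CC[Al](CC)C#C[C@@H]([C@@H](O[Si](CC)(CC)CC)CCc1ccccc1)[C@@H](O[Si](C)(C)C(C)(C)C)C#COC | intermediate
25 | methyl 3-[(1R,2R)-1-{(3S,4R)-4-(tert-butyldimethylsilyloxy)-6-methoxy-3-[(1S)-3-phenyl-1-(triethylsilyloxy)propyl]hexa-1,5-diyn-1-yl}-2-hydroxy-3-methyl-3-(triethylsilyloxy)butyl]-4-(triisopropylsilyloxy)benzoate | COC(=O)c1ccc(O[Si](C(C)C)(C(C)C)C(C)C)c([C@H]([C@@H](O)C(C)(C)O[Si](CC)(CC)CC)C#C[C@@H]([C@@H](O[Si](CC)(CC)CC)CCc2ccccc2)[C@@H](O[Si](C)(C)C(C)(C)C)C#COC)c1 | intermediate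
26 | methyl 3-[(2R,3R)-5-{(1S,2R)-2-(tert-butyldimethylsilyloxy)-4-methoxy-1-[(1S)-3-phenyl-1-(triethylsilyloxy)propyl]but-3-yn-1-yl}-2-[2-(triethylsilyloxy)propan-2-yl]-2,3-dihydrofuran-3-yl]-4-(triisopropylsilyloxy)benzoate | COC(=O)c1ccc(O[Si](C(C)C)(C(C)C)C(C)C)c([C@H]2C=C(O[C@H]2C(C)(C)O[Si](CC)(CC)CC)[C@@H]([C@@H](O[Si](CC)(CC)CC)CCc2ccccc2)[C@@H](O[Si](C)(C)C(C)(C)C)C#COC)c1 | intermediate
27 | methyl 3-[(2R,3S,6S,7S)-6-(tert-butyldimethylsilyloxy)-4-methoxy-7-[(1S)-3-phenyl-1-(triethylsilyloxy)propyl]-2-[2-(triethylsilyloxy)propan-2-yl]-2,3,6,7-tetrahydro-1-benzofuran-3-yl]-4-(triisopropylsilyloxy)benzoate | COC(=O)c1ccc(O[Si](C(C)C)(C(C)C)C(C)C)c([C@H]2C3=C(O[C@H]2C(C)(C)O[Si](CC)(CC)CC)[C@@H]([C@@H](O[Si](CC)(CC)CC)CCc2ccccc2)[C@@H](O[Si](C)(C)C(C)(C)C)C=C3OC)c1 | intermediate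
28 | methyl 3-[(2R,3S,6S,7S)-6-(tert-butyldimethylsilyloxy)-7-[(1S)-1-hydroxy-3-phenylpropyl]-4-methoxy-2-[2-(triethylsilyloxy)propan-2-yl]-2,3,6,7-tetrahydro-1-benzofuran-3-yl]-4-(triisopropylsilyloxy)benzoate | COC(=O)c1ccc(O[Si](C(C)C)(C(C)C)C(C)C)c([C@H]2C3=C(O[C@H]2C(C)(C)O[Si](CC)(CC)CC)[C@@H]([C@@H](O)CCc2ccccc2)[C@@H](O[Si](C)(C)C(C)(C)C)C=C3OC)c1 | intermediate
29 | methyl 3-[(2R,3S,6S,7S)-6-(tert-butyldimethylsilyloxy)-4-methoxy-7-(3-phenylpropanoyl)-2-[2-(triethylsilyloxy)propan-2-yl]-2,3,6,7-tetrahydro-1-benzofuran-3-yl]-4-(triisopropylsilyloxy)benzoate | COC(=O)c1ccc(O[Si](C(C)C)(C(C)C)C(C)C)c([C@H]2C3=C(O[C@H]2C(C)(C)O[Si](CC)(CC)CC)[C@@H](C(=O)CCc2ccccc2)[C@@H](O[Si](C)(C)C(C)(C)C)C=C3OC)c1 | intermediate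
30 | methyl 4-hydroxy-3-[(2R,3S,6S,7S)-6-hydroxy-2-(2-hydroxypropan-2-yl)-4-methoxy-7-(3-phenylpropanoyl)-2,3,6,7-tetrahydro-1-benzofuran-3-yl]benzoate (CNP0080427.1) | COC(=O)c1ccc(O)c([C@H]2C3=C(O[C@H]2C(C)(C)O)[C@@H](C(=O)CCc2ccccc2)[C@@H](O)C=C3OC)c1 | target

**Step count and risks**

Total step count: 18. Longest linear sequence: 14 steps (steps 5–18); steps 1–4 form the convergent branch that joins at step 14.

Steps most likely to fail:

1. Step 15 (the step proposed as a new method). The cascade may stall after the first ring closure. The ynol ether may be hydrated or ionised before the C–C bond forms. A silyl ether oxygen may add in place of the free hydroxyl. Trace acid may cause loss of the C6 silyloxy group with aromatisation of the new ring. The fallback sets out from 25 and comes back at 27. It separates the two ring closures and uses a different activation for each, both with precedent on their own substrate classes. First, 25 is cyclised to the dihydrofuran 26, now isolated, by the known divalent-palladium-catalysed 5-endo-dig cycloisomerisation of 3-alkyn-1-ols (PdCl2(PhCN)2, THF, 23 °C). Then 26 is closed to 27 by the known proton-promoted ketenium cyclisation of oxygen-substituted alkynes onto a tethered alkene (HNTf2, 10 mol%, CH2Cl2, −78 °C, Et3N quench). No compound outside the list is made (F0).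

2. Step 12. Facial selectivity may be poor if the dibromovinyl group competes with the silyloxyalkyl branch for the anti position. The α-branched aldehyde may be enolised by the acetylide. Residual amide base may attack the dibromoalkene. The fallback sets out from 21 as obtained (mixture of C3 epimers) and comes back at 21. The mixture is oxidised with Dess–Martin periodinane and pyridine to the ynone (4S)-6,6-dibromo-1-methoxy-4-[(1S)-3-phenyl-1-(triethylsilyloxy)propyl]hex-5-en-1-yn-3-one F1. This is reduced under reagent control by CBS reduction ((R)-2-methyl-CBS-oxazaborolidine, catecholborane, toluene, −78 °C). The alkynyl group acts as the small substituent, so the (3R)-alcohol 21 should result whatever the substrate bias.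

3. Step 16. The methyl dienol ether may hydrolyse, or the allylic C6 silyloxy group may ionise, during exposure to acidic fluoride. Discrimination between the four silyl ethers may be incomplete. Step 18 shares this lability and is run buffered for the same reason. The fallback sets out from 27 and comes back at 29. It replaces deprotection followed by oxidation with one oxidative desilylation: IBX in DMSO at 23 °C, known to convert triethylsilyl ethers directly into carbonyl compounds while tert-butyldimethylsilyl ethers stay intact. This avoids fluoride and acid at this stage and makes no compound outside the list (F0).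

Further compounds
F0 | step 15 | none | none
F1 | step 12 | (4S)-6,6-dibromo-1-methoxy-4-[(1S)-3-phenyl-1-(triethylsilyloxy)propyl]hex-5-en-1-yn-3-one | BrC(Br)=C[C@@H]([C@@H](O[Si](CC)(CC)CC)CCc1ccccc1)C(=O)C#COC
F0 | step 16 | none | none
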